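Atom labels follow chromane numbering throughout: ring B is O1, C2, C3, C4, C4a, C8a; ring A is C4a, C5, C6, C7, C8, C8a; the long side chain on C6 starts at C1' and C2'.

## The problem

Target 34 is a dearomatised chromanone acid. Ring A is a cyclohexane-1,3,5-trione oxygenated at C5, C7 and C8a, fused through C4a–C8a to a cis-2,3-dimethyl dihydropyranone ring B whose oxygen O1 sits on C8a, the carbon para to quaternary C6. Its five stereocentres fall into three groups that cannot communicate: C2/C3 in ring B (2R,3S), C6 with its 1,3-neighbour C2' (6S,2'R), and the benzylic carbon on C8 (R). Only C2' and C6 are close enough for one to control the other, so the other centres have to arrive as single enantiomers. The pairs C5/C7 and O5/O8a differ only through C6 and must be told apart by connectivity, not by reagent preference. The molecule carries three acid-sensitive alkenes placed to cyclise onto enol oxygens, a vinylogous acid, a cis ring B that base can epimerise at C3 or open by retro-oxa-Michael reaction, and a C2' branch point that passes through an enolisable aldehyde. The enabling feature is that C6 lies between the C5 and C7 carbonyls and is one methylene (C1') away from C2'. C7, C6, C1', C2' and the carbon that becomes the isobutenyl CH can therefore be closed with one oxygen into a six-membered lactone: its chair relates C6 to C2', its carbonyl is C7 and is thereby distinguished from C5, and its alkoxide is the leaving group for a Dieckmann closure of ring A.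

## Retrosynthesis

**Acid and isobutenyl group (34 ⇒ 32 ⇒ 31 ⇒ 30 ⇒ 29).** The acid is taken back to tert-butyl ester 32, which a silyl triflate cleaves under buffered conditions; a methyl ester would need saponification, which the cis ring B would not survive. The isobutenyl C=C is cut to aldehyde 31, then to alcohol 30 and its silyl ether 29. This cut is dictated by the key step, in which the carbinol carbon of 30 is the lactone CH2–O. Oxidation and olefination are placed after ring B closure, when C4a is fully substituted and can no longer condense with the aldehyde. The forward reactions must olefinate an α-branched aldehyde without enolising C2'.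

**Ring B (29 ⇒ 27 ⇒ 20 + 25).** O1–C8a and then C4–C4a are cut, giving trione 20 and silyl-protected (2S,3R)-3-hydroxy-2-methylbutanoic acid 25 by way of C4a-acyl trione 27. Both ring B stereocentres are bought in one aldol reaction and never made on the ring system. O1–C8a forms by addition–elimination at the C8a carbonyl with the carbinol C–O bond intact, so the syn acid gives the cis ring with retention. The neighbouring cut at O1–C2 (displacement at the carbinol carbon) needs the anti acid and has to outrun this same cyclodehydration. A cut at C2–C3 or a conjugate addition to a tigloyl group would leave both centres uncontrolled. Regiochemistry rests on sterics: an alcohol adds to the C8a carbonyl, flanked by two sp2 carbons, more easily than to C5, flanked by quaternary C6. The primary alcohol of 19 is silylated (20) so that it is neither acylated nor drawn into an enol ether of its own.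

**Ring A (19 ⇒ 18), the key cut.** The C7–C8 bond is cut, and C7 is reconnected to the C2' oxygen as the δ-lactone of diketone 18. The neighbouring cuts are worse. Closing at C4a–C8a would require an intermolecular C7–C8 acylation by one of two near-identical ester arms of a glutarate. Closing at C5–C6 or C6–C7 would form the quaternary centre in the ring closure with nothing to direct it. Precursor 18 has no carbocycle; ring A, the C5/C7 distinction and the position of the C8 substituent all follow from its connectivity. The forward reaction must generate the C8 carbanion of a 1,3-diketone dianion and have it attack the lactone in preference to the ester.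

**Diketone arm (18 ⇒ 12 + 16).** The C4a–C8a bond is cut to acetyl lactone 12 and hemiester 16. This is the convergent point: two fragments of similar size, each carrying its own stereochemistry, are joined by a Claisen acylation. The acetyl methyl of 12 is its only enolisable position, so no regiochemical question arises.

**Quaternary C6 (12 ⇒ 11 ⇒ 9 + 10).** The C6–acetyl bond is cut first and the C6–prenyl bond second. The order is not free: the second electrophile enters a δ-lactone enolate axially, trans to the C5 substituent of the lactone, and the target needs the acyl group trans to the C2' chain. Prenyl bromide 10 therefore goes on first. Lactone 9 has one stereocentre.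

**Lactone (9 ⇒ 7 ⇒ 5 + 6; 5 ⇒ 2 + 3; 2 ⇒ 1).** The bond between C2' and the future C1' is cut as an auxiliary-controlled Michael addition of imide 5 to acrylate 6. The alternative, enzymatic desymmetrisation of a 2-alkylpropane-1,3-diol followed by two-carbon homologation, is three to four steps longer and depends on how well a lipase recognises this particular alkyl group. Acid 2 comes from keto acid 1 by methylenation.

**Hemiester (16 ⇒ 15 ⇒ 14 ⇒ 13).** The ester C–O bond is cut back to meso anhydride 13. Catalytic methanolysis sets the benzylic centre, and an ester exchange (14 to 15 to 16) installs the tert-butyl group that the key step needs and moves the free acid to the other arm.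

**Ring B acid (25 ⇒ 23 ⇒ 22 ⇒ 21).** The C2–C3 bond of the acid is cut as a syn-selective boron aldol of propionimide 21 with the two-carbon aldehyde.

## Roads not taken

**Alternative 1:** Here no skeletal bond is cut at the key stage. The symmetric trione A1, in which C6 is not yet a stereocentre, is cyclodehydrated under acid so that the C2' hydroxymethyl arm binds one of the two flanking carbonyls as a six-membered enol ether, A2. The step is reversible, so the two diastereomers equilibrate through A1 and the C2' centre selects C6 thermodynamically. Its merits are real: A1 should be reachable in far fewer steps than lactone 12, no cryogenic enolate chemistry is needed, and the tether marks the C5 oxygen for later regiocontrol, which the chosen plan secures only through sterics. Its weak points are structural. The two diastereomers of A2 differ only in which of two similar groups on C6 (the prenyl methylene or the ring carbonyl carbon) is axial on the new oxane ring, so the equilibrium preference should be small. The C8 substituent with its benzylic centre must then be put onto A2 with two nucleophilic ring carbons competing and nothing to control the new centre. The tether must finally be hydrolysed beside the ring B enol ether. The chosen plan pays with a longer linear sequence but sets C6 kinetically in an enolate reaction of known facial bias and brings the benzylic centre in already resolved.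

**Alternative 2:** Ring B is cut at C2–C3 and O1–C8a. The forward step combines the tris-enol ether A3 with acetaldehyde under a chiral Ti(Oi-Pr)4/BINOL Lewis acid in an aldol-type [4+2] process and loses methanol to give A4. It is the most economical way to make ring B: one catalytic step from the simplest aldehyde, with O1 fixed on C8a by the position of the methyl enol ether. It would replace steps 13 to 17 of the chosen plan. Its weak points lie in the substrate. A3 needs a regiodefined C8a methyl enol ether and a geometrically pure Z silyl enol ether on a system with four enolisable carbonyls. The diene terminus C8a is fully substituted and part of a ring, so it is much less reactive than the simple dienes for which this catalysis is established. The catalyst must override whatever bias C6 exerts, and acetaldehyde is a poor partner for enantioselective Lewis acid catalysis. This alternative is silent on ring A and C6. The chosen plan accepts a three-step chiral acid (25) in exchange for ring B stereochemistry that is fixed before the acid touches the ring system.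

**Alternative 3:** Ring B is cut at O1–C2. The tethered precursor A5, carrying the anti (2S,3S)-hydroxyacyl group on C4a, is closed under PPh3 and diisopropyl azodicarboxylate with inversion at C2 to give A6. The merits are stereospecificity, neutral conditions, an acid that is one alkylation away from a commercial hydroxybutanoate (shorter than the aldol route to 25), and a tether that blocks the C5 oxygen with certainty. The weak points are that a β-hydroxy ketone beside a vinylogous acid can cyclodehydrate on its own with retention, which here gives the trans ring, so any leakage erodes the cis:trans purity. The betaine can also eliminate the activated alcohol to a tigloyl group. The tether inherits the removal problem of Alternative 1. The chosen plan uses the same chiral-pool logic but the syn acid, so that the spontaneous pathway is the productive one, and keeps the invertive closure in reserve as the fallback for step 17.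

Key step: step 11

Assumption 1: hydroquinidine anthraquinone-1,4-diyl diether, (DHQD)2AQN, is taken to open anhydride 13 to the (S)-hemiester 14; if the sense is the reverse, the pseudoenantiomeric hydroquinine catalyst (DHQ)2AQN is used and nothing else changes.

Assumption 2: the polycarbonyl compounds 19, 20 and 26 to 34 are tautomeric mixtures; each is written in one convenient enol form.

## Route

Step 1
Reactants: 1 5-oxohexanoic acid
Product: 2 5-methylhex-5-enoic acid
Conditions: Ph3PCH3Br (2.5 equiv), KOt-Bu (2.5 equiv), THF, 0 °C → rt; aq. HCl work-up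
Reagents that add atoms: methyltriphenylphosphonium bromide, C[P+](c1ccccc1)(c1ccccc1)c1ccccc1.[Br-]
Why: Wittig methylenation of the ketone; the first equivalent of ylide only forms the inert carboxylate, and 2 is recovered on acidification.

Step 2
Reactants: 2 5-methylhex-5-enoic acid; 3 (4S)-4-benzyl-1,3-oxazolidin-2-one
Product: 5 (4S)-4-benzyl-3-(5-methylhex-5-enoyl)-1,3-oxazolidin-2-one, via mixed pivalic anhydride 4 (not isolated)
Conditions: t-BuCOCl, Et3N, THF, −20 °C; then 3, LiCl, −20 °C → rt
Reagents that add atoms: none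
Why: N-acylation of the oxazolidinone auxiliary through a mixed anhydride; the hindered pivaloyl carbonyl directs the nucleophile to the desired acyl group.

Step 3
Reactants: 5 (4S)-4-benzyl-3-(5-methylhex-5-enoyl)-1,3-oxazolidin-2-one; 6 tert-butyl acrylate
Product: 7 tert-butyl (4R)-4-{[(4S)-4-benzyl-2-oxo-1,3-oxazolidin-3-yl]carbonyl}-7-methyloct-7-enoate
Conditions: TiCl4, Ti(Oi-Pr)4 (3:1), i-Pr2NEt, CH2Cl2, 0 °C; then 6, 0 °C → rt
Reagents that add atoms: none
Why: Michael addition of the chlorotitanium enolate of an N-acyl oxazolidinone to an acrylate; the chelated Z-enolate is attacked on the face opposite the benzyl group, the same sense as Evans alkylation, which sets the future C2' as (R).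

Step 4
Reactants: 7 tert-butyl (4R)-4-{[(4S)-4-benzyl-2-oxo-1,3-oxazolidin-3-yl]carbonyl}-7-methyloct-7-enoate
Product: 9 (5R)-5-(3-methylbut-3-en-1-yl)oxan-2-one, via hydroxy ester 8 (not isolated)
Conditions: LiBH4, MeOH (1 equiv), THF, 0 °C; aqueous work-up; then TsOH·H2O (10 mol %), toluene, 50 °C
Reagents that add atoms: none
Why: Reductive removal of the auxiliary (the imide is reduced much faster than the tert-butyl ester) followed by acid-catalysed lactonisation (intramolecular transesterification); the stereocentre is never α to a carbonyl and cannot epimerise.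

Step 5
Reactants: 9 (5R)-5-(3-methylbut-3-en-1-yl)oxan-2-one; 10 prenyl bromide (1-bromo-3-methylbut-2-ene)
Product: 11 (5R)-5-(3-methylbut-3-en-1-yl)-3-(3-methylbut-2-en-1-yl)oxan-2-one (mixture of C3 epimers)
Conditions: LiN(i-Pr)2 (1.05 equiv), THF, −78 °C; then 10, −78 → −30 °C
Reagents that add atoms: none
Why: SN2 alkylation of a δ-lactone lithium enolate with an allylic bromide; the C3 configuration is irrelevant because C3 is enolised again in step 6.

Step 6
Reactants: 11 (5R)-5-(3-methylbut-3-en-1-yl)-3-(3-methylbut-2-en-1-yl)oxan-2-one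
Product: 12 (3S,5R)-3-acetyl-5-(3-methylbut-3-en-1-yl)-3-(3-methylbut-2-en-1-yl)oxan-2-one
Conditions: LiN(i-Pr)2, THF, −78 → −40 °C; enolate transferred into AcCl (3 equiv), THF, −78 °C
Reagents that add atoms: acetyl chloride, CC(=O)Cl
Why: Crossed Claisen C-acylation of a fully substituted ester enolate by an acid chloride, with inverse addition to limit proton transfer to the product. The half-chair enolate holds the C5 chain pseudoequatorial and is attacked axially, anti to that chain, so the acetyl group enters trans to it and the future C6 is set (3S in 12).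

Step 7
Reactants: 13 3-phenylglutaric anhydride
Product: 14 (3S)-5-methoxy-5-oxo-3-phenylpentanoic acid
Conditions: (DHQD)2AQN, hydroquinidine anthraquinone-1,4-diyl diether (10 mol %), MeOH (10 equiv), Et2O, −40 °C
Reagents that add atoms: methanol, CO
Why: Cinchona-alkaloid-catalysed enantioselective alcoholysis (desymmetrisation) of a meso cyclic anhydride; general-base catalysis by the quinuclidine nitrogen differentiates the enantiotopic carbonyls and fixes the benzylic centre.

Step 8
Reactants: 14 (3S)-5-methoxy-5-oxo-3-phenylpentanoic acid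
Product: 15 1-tert-butyl 5-methyl (3R)-3-phenylpentanedioate
Conditions: tert-butyl 2,2,2-trichloroacetimidate, CH2Cl2/cyclohexane, rt
Reagents that add atoms: tert-butyl 2,2,2-trichloroacetimidate, CC(C)(C)OC(=N)C(Cl)(Cl)Cl
Why: Esterification of a carboxylic acid with a trichloroacetimidate, the acid itself serving as catalyst; the neutral conditions cannot re-form the anhydride, so the stereocentre stays defined.

Step 9
Reactants: 15 1-tert-butyl 5-methyl (3R)-3-phenylpentanedioate
Product: 16 (3R)-5-tert-butoxy-5-oxo-3-phenylpentanoic acid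
Conditions: LiOH·H2O, THF/H2O, 0 °C; 1 M HCl to pH 3
Reagents that add atoms: lithium hydroxide, [Li+].[OH-]
Why: Selective saponification of the methyl ester beside the hindered tert-butyl ester; the free acid now sits on the arm that will become C8a, and the stereocentre, β to both carbonyls, is untouched.

Step 10
Reactants: 12 (3S,5R)-3-acetyl-5-(3-methylbut-3-en-1-yl)-3-(3-methylbut-2-en-1-yl)oxan-2-one; 16 (3R)-5-tert-butoxy-5-oxo-3-phenylpentanoic acid
Product: 18 tert-butyl (3R)-7-[(3S,5R)-5-(3-methylbut-3-en-1-yl)-3-(3-methylbut-2-en-1-yl)-2-oxooxan-3-yl]-5,7-dioxo-3-phenylheptanoate, via acyl imidazole 17 (not isolated)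
Conditions: 16, 1,1'-carbonyldiimidazole, THF, rt; separately 12, LiN(SiMe3)2 (3.2 equiv), THF, −78 °C; then the solution of 17, −78 → −30 °C; aq. NH4Cl
Reagents that add atoms: none
Why: Claisen-type C-acylation of a methyl ketone lithium enolate by an acyl imidazole; the acetyl methyl is the only enolisable position of 12, and the extra base absorbs the imidazole N–H and the more acidic 1,3-diketone as it forms.

Step 11
Reactants: 18 tert-butyl (3R)-7-[(3S,5R)-5-(3-methylbut-3-en-1-yl)-3-(3-methylbut-2-en-1-yl)-2-oxooxan-3-yl]-5,7-dioxo-3-phenylheptanoate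
Product: 19 tert-butyl (3R)-3-{(5S)-2-hydroxy-5-[(2R)-2-(hydroxymethyl)-5-methylhex-5-en-1-yl]-5-(3-methylbut-2-en-1-yl)-4,6-dioxocyclohex-1-en-1-yl}-3-phenylpropanoate
Conditions: LiN(i-Pr)2 (3.5 equiv), THF, −78 → 0 °C; AcOH, −78 °C; aqueous work-up
Reagents that add atoms: none
Why: The base removes in turn the central C4a proton, an α-proton of the tert-butyl ester and a C8 proton; the C8 carbanion of the resulting 1,3-diketone dianion adds to the lactone carbonyl C7, the tetrahedral intermediate expels the primary alkoxide, and the trione is deprotonated at once to its bis-enolate. The closest known reaction type is the terminal-carbon acylation of β-diketone dianions by esters and its intramolecular form, the Dieckmann-type closure of 3,5-diketo esters to cyclohexane-1,3,5-triones. Ring A closes in a 6-(enolendo)-exo-trig mode, which Baldwin's rules for enolates allow. No stereocentre is formed: C8 ends as an enol carbon, and C6, C2' and the benzylic centre are spectators, none of them α to a carbonyl. Site selectivity is structural: C8 is the last-formed and most nucleophilic carbon, C4a could reach C7 only through a four-membered ring, and C6 has no proton. Chemoselectivity for the lactone over the ester rests on the ester being present as its lithium enolate, which is not an electrophile, and on its tert-butyl group; if an enolate oxygen acylates first, the enol lactone formed is converted by the same base into the same trione. The vinylogous-acid enolate of 19 is the thermodynamic sink that draws the reversible Claisen step forward.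

Step 12
Reactants: 19 tert-butyl (3R)-3-{(5S)-2-hydroxy-5-[(2R)-2-(hydroxymethyl)-5-methylhex-5-en-1-yl]-5-(3-methylbut-2-en-1-yl)-4,6-dioxocyclohex-1-en-1-yl}-3-phenylpropanoate
Product: 20 tert-butyl (3R)-3-{(5S)-5-[(2R)-2-({[tert-butyl(diphenyl)silyl]oxy}methyl)-5-methylhex-5-en-1-yl]-2-hydroxy-5-(3-methylbut-2-en-1-yl)-4,6-dioxocyclohex-1-en-1-yl}-3-phenylpropanoate
Conditions: t-BuPh2SiCl, imidazole, DMF, 0 °C → rt; aq. citric acid/MeOH work-up
Reagents that add atoms: tert-butyl(chloro)diphenylsilane, CC(C)(C)[Si](Cl)(c1ccccc1)c1ccccc1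
Why: Silylation of the primary alcohol; any enol silyl ether of the vinylogous acid is hydrolysed in the acidic work-up. The free alcohol would otherwise be acylated in step 16 and form its own enol ether with a ring carbonyl in step 17.

Step 13
Reactants: 21 (4S)-4-benzyl-3-propanoyl-1,3-oxazolidin-2-one
Product: 22 (4S)-4-benzyl-3-[(2S,3R)-3-hydroxy-2-methylbutanoyl]-1,3-oxazolidin-2-one
Conditions: Bu2BOTf, i-Pr2NEt, CH2Cl2, 0 °C; MeCHO, −78 → 0 °C; pH 7 buffer, MeOH, H2O2
Reagents that add atoms: acetaldehyde, CC=O
Why: Evans syn aldol reaction; the Z-boron enolate reacts through a Zimmerman–Traxler chair with the auxiliary dipole opposed, giving the (2S,3R) syn adduct that carries both ring B stereocentres.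

Step 14
Reactants: 22 (4S)-4-benzyl-3-[(2S,3R)-3-hydroxy-2-methylbutanoyl]-1,3-oxazolidin-2-one
Product: 23 (4S)-4-benzyl-3-{(2S,3R)-2-methyl-3-[(triethylsilyl)oxy]butanoyl}-1,3-oxazolidin-2-one
Conditions: Et3SiOTf, 2,6-lutidine, CH2Cl2, 0 °C
Reagents that add atoms: triethylsilyl trifluoromethanesulfonate, CC[Si](CC)(CC)OS(=O)(=O)C(F)(F)F
Why: Silylation of the secondary alcohol with a silyl triflate and a hindered base; the triethylsilyl group prevents self-acylation in step 16 and is labile enough to come off under the conditions of step 17.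

Step 15
Reactants: 23 (4S)-4-benzyl-3-{(2S,3R)-2-methyl-3-[(triethylsilyl)oxy]butanoyl}-1,3-oxazolidin-2-one
Product: 25 (2S,3R)-2-methyl-3-[(triethylsilyl)oxy]butanoic acid, via peroxy acid 24 (not isolated)
Conditions: LiOH, H2O2, THF/H2O, 0 °C; Na2SO3; HCl to pH 3
Reagents that add atoms: hydrogen peroxide, OO
Why: Hydroperoxide cleavage of the N-acyl oxazolidinone; the hydroperoxide anion attacks the exocyclic carbonyl selectively and is too weakly basic to epimerise the α-centre, and sulfite reduces the peroxy acid to the acid.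

Step 16
Reactants: 20 tert-butyl (3R)-3-{(5S)-5-[(2R)-2-({[tert-butyl(diphenyl)silyl]oxy}methyl)-5-methylhex-5-en-1-yl]-2-hydroxy-5-(3-methylbut-2-en-1-yl)-4,6-dioxocyclohex-1-en-1-yl}-3-phenylpropanoate; 25 (2S,3R)-2-methyl-3-[(triethylsilyl)oxy]butanoic acid
Product: 27 tert-butyl (3R)-3-{(3R)-3-[(2R)-2-({[tert-butyl(diphenyl)silyl]oxy}methyl)-5-methylhex-5-en-1-yl]-2,4-dihydroxy-3-(3-methylbut-2-en-1-yl)-5-{(2S,3R)-2-methyl-3-[(triethylsilyl)oxy]butanoyl}-6-oxocyclohexa-1,4-dien-1-yl}-3-phenylpropanoate, via enol ester 26 (not isolated)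
Conditions: N,N'-dicyclohexylcarbodiimide, 4-(dimethylamino)pyridine (1.2 equiv), CH2Cl2, 0 °C → rt
Reagents that add atoms: none
Why: Steglich-type O-acylation of the vinylogous acid followed by 4-(dimethylamino)pyridine-mediated O-to-C acyl migration, the standard C-acylation of cyclic 1,3-diones; C4a is the only ring carbon at which C-acylation ends in a chelated, enolised triketone, so acyl transfer funnels there.

Step 17
Reactants: 27 tert-butyl (3R)-3-{(3R)-3-[(2R)-2-({[tert-butyl(diphenyl)silyl]oxy}methyl)-5-methylhex-5-en-1-yl]-2,4-dihydroxy-3-(3-methylbut-2-en-1-yl)-5-{(2S,3R)-2-methyl-3-[(triethylsilyl)oxy]butanoyl}-6-oxocyclohexa-1,4-dien-1-yl}-3-phenylpropanoate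
Product: 29 tert-butyl (3R)-3-{(2R,3S,6R)-6-[(2R)-2-({[tert-butyl(diphenyl)silyl]oxy}methyl)-5-methylhex-5-en-1-yl]-4-hydroxy-2,3-dimethyl-6-(3-methylbut-2-en-1-yl)-5,7-dioxo-3,5,6,7-tetrahydro-2H-chromen-8-yl}-3-phenylpropanoate, via hydroxy ketone 28 (not isolated)
Conditions: HF·pyridine, pyridine, THF, 0 °C; then camphor-10-sulfonic acid (10 mol %), 4 Å molecular sieves, CH2Cl2, rt
Reagents that add atoms: none
Why: Fluoride removes the triethylsilyl ether, and acid-catalysed cyclodehydration (vinylogous ester formation from a δ-hydroxy β-diketone) closes ring B. The hydroxyl adds to the C8a carbonyl, whose faces are open, in preference to C5, which is shielded by quaternary C6. The carbinol C–O bond is never broken, so the syn acid gives the cis (2R,3S) ring with retention.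

Step 18
Reactants: 29 tert-butyl (3R)-3-{(2R,3S,6R)-6-[(2R)-2-({[tert-butyl(diphenyl)silyl]oxy}methyl)-5-methylhex-5-en-1-yl]-4-hydroxy-2,3-dimethyl-6-(3-methylbut-2-en-1-yl)-5,7-dioxo-3,5,6,7-tetrahydro-2H-chromen-8-yl}-3-phenylpropanoate
Product: 30 tert-butyl (3R)-3-{(2R,3S,6R)-4-hydroxy-6-[(2R)-2-(hydroxymethyl)-5-methylhex-5-en-1-yl]-2,3-dimethyl-6-(3-methylbut-2-en-1-yl)-5,7-dioxo-3,5,6,7-tetrahydro-2H-chromen-8-yl}-3-phenylpropanoate
Conditions: Bu4NF, AcOH (1:1), THF, rt
Reagents that add atoms: none
Why: Fluoride desilylation, buffered with acetic acid so that the cis ring B is not exposed to base.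

Step 19
Reactants: 30 tert-butyl (3R)-3-{(2R,3S,6R)-4-hydroxy-6-[(2R)-2-(hydroxymethyl)-5-methylhex-5-en-1-yl]-2,3-dimethyl-6-(3-methylbut-2-en-1-yl)-5,7-dioxo-3,5,6,7-tetrahydro-2H-chromen-8-yl}-3-phenylpropanoate
Product: 31 tert-butyl (3R)-3-{(2R,3S,6R)-6-[(2R)-2-formyl-5-methylhex-5-en-1-yl]-4-hydroxy-2,3-dimethyl-6-(3-methylbut-2-en-1-yl)-5,7-dioxo-3,5,6,7-tetrahydro-2H-chromen-8-yl}-3-phenylpropanoate
Conditions: Dess–Martin periodinane, NaHCO3, CH2Cl2, 0 °C → rt
Reagents that add atoms: none
Why: Dess–Martin oxidation under buffered, non-enolising conditions that keep the α-stereocentre C2'; C4a is now fully substituted, so the ring has no carbon left that can condense with the aldehyde.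

Step 20
Reactants: 31 tert-butyl (3R)-3-{(2R,3S,6R)-6-[(2R)-2-formyl-5-methylhex-5-en-1-yl]-4-hydroxy-2,3-dimethyl-6-(3-methylbut-2-en-1-yl)-5,7-dioxo-3,5,6,7-tetrahydro-2H-chromen-8-yl}-3-phenylpropanoate
Product: 32 tert-butyl (3R)-3-{(2R,3S,6S)-4-hydroxy-2,3-dimethyl-6-(3-methylbut-2-en-1-yl)-6-[(2R)-5-methyl-2-(2-methylprop-1-en-1-yl)hex-5-en-1-yl]-5,7-dioxo-3,5,6,7-tetrahydro-2H-chromen-8-yl}-3-phenylpropanoate
Conditions: i-PrPPh3I (3 equiv), n-BuLi, THF, 0 °C; then 31, −78 → 0 °C
Reagents that add atoms: isopropyltriphenylphosphonium iodide, CC(C)[P+](c1ccccc1)(c1ccccc1)c1ccccc1.[I-]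
Why: Wittig olefination with the non-stabilised isopropylidene ylide; one equivalent is consumed by the chelated enol, whose anion then shields ring B, and addition to the aldehyde at low temperature should outrun its enolisation. The new alkene has no E/Z issue.

Step 21
Reactants: 32 tert-butyl (3R)-3-{(2R,3S,6S)-4-hydroxy-2,3-dimethyl-6-(3-methylbut-2-en-1-yl)-6-[(2R)-5-methyl-2-(2-methylprop-1-en-1-yl)hex-5-en-1-yl]-5,7-dioxo-3,5,6,7-tetrahydro-2H-chromen-8-yl}-3-phenylpropanoate
Product: 34 (3R)-3-{(2R,3S,6S)-4-hydroxy-2,3-dimethyl-6-(3-methylbut-2-en-1-yl)-6-[(2R)-5-methyl-2-(2-methylprop-1-en-1-yl)hex-5-en-1-yl]-5,7-dioxo-3,5,6,7-tetrahydro-2H-chromen-8-yl}-3-phenylpropanoic acid, via bis(trimethylsilyl) derivative 33 (not isolated)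
Conditions: Me3SiOTf (3 equiv), 2,6-lutidine, CH2Cl2, 0 °C; then pH 5 buffer/THF
Reagents that add atoms: none
Why: Silyl-triflate-mediated cleavage of the tert-butyl ester (silylation of the carbonyl and loss of isobutene) under buffered, aprotic conditions that spare the three alkenes and the cis ring B; aqueous work-up hydrolyses the silyl ester and the silyl enol ether.

## Compound list

1 | 5-oxohexanoic acid | CC(=O)CCCC(=O)O | starting material
2 | 5-methylhex-5-enoic acid | C=C(C)CCCC(=O)O | intermediate
3 | (4S)-4-benzyl-1,3-oxazolidin-2-one | O=C1N[C@@H](Cc2ccccc2)CO1 | starting material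
4 | 5-methylhex-5-enoic pivalic anhydride | C=C(C)CCCC(=O)OC(=O)C(C)(C)C | intermediate
5 | (4S)-4-benzyl-3-(5-methylhex-5-enoyl)-1,3-oxazolidin-2-one | C=C(C)CCCC(=O)N1[C@@H](Cc2ccccc2)COC1=O | intermediate
6 | tert-butyl acrylate | C=CC(=O)OC(C)(C)C | starting material
7 | tert-butyl (4R)-4-{[(4S)-4-benzyl-2-oxo-1,3-oxazolidin-3-yl]carbonyl}-7-methyloct-7-enoate | C=C(C)CC[C@H](CCC(=O)OC(C)(C)C)C(=O)N1[C@@H](Cc2ccccc2)COC1=O | intermediate
8 | tert-butyl (4R)-4-(hydroxymethyl)-7-methyloct-7-enoate | C=C(C)CC[C@H](CCC(=O)OC(C)(C)C)CO | intermediate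
9 | (5R)-5-(3-methylbut-3-en-1-yl)oxan-2-one | C=C(C)CC[C@H]1COC(=O)CC1 | intermediate
10 | prenyl bromide (1-bromo-3-methylbut-2-ene) | CC(C)=CCBr | starting material
11 | (5R)-5-(3-methylbut-3-en-1-yl)-3-(3-methylbut-2-en-1-yl)oxan-2-one, C3 epimers | C=C(C)CC[C@H]1COC(=O)C(CC=C(C)C)C1 | intermediate
12 | (3S,5R)-3-acetyl-5-(3-methylbut-3-en-1-yl)-3-(3-methylbut-2-en-1-yl)oxan-2-one | C=C(C)CC[C@H]1COC(=O)[C@@](CC=C(C)C)(C1)C(C)=O | intermediate
13 | 3-phenylglutaric anhydride | O=C1CC(c2ccccc2)CC(=O)O1 | starting material
14 | (3S)-5-methoxy-5-oxo-3-phenylpentanoic acid | OC(=O)C[C@@H](CC(=O)OC)c1ccccc1 | intermediate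
15 | 1-tert-butyl 5-methyl (3R)-3-phenylpentanedioate | CC(C)(C)OC(=O)C[C@@H](CC(=O)OC)c1ccccc1 | intermediate
16 | (3R)-5-tert-butoxy-5-oxo-3-phenylpentanoic acid | CC(C)(C)OC(=O)C[C@@H](CC(=O)O)c1ccccc1 | intermediate
17 | tert-butyl (3R)-5-(1H-imidazol-1-yl)-5-oxo-3-phenylpentanoate | CC(C)(C)OC(=O)C[C@@H](CC(=O)n1ccnc1)c1ccccc1 | intermediate
18 | tert-butyl (3R)-7-[(3S,5R)-5-(3-methylbut-3-en-1-yl)-3-(3-methylbut-2-en-1-yl)-2-oxooxan-3-yl]-5,7-dioxo-3-phenylheptanoate | C=C(C)CC[C@H]1COC(=O)[C@@](CC=C(C)C)(C1)C(=O)CC(=O)C[C@H](CC(=O)OC(C)(C)C)c1ccccc1 | intermediate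
19 | tert-butyl (3R)-3-{(5S)-2-hydroxy-5-[(2R)-2-(hydroxymethyl)-5-methylhex-5-en-1-yl]-5-(3-methylbut-2-en-1-yl)-4,6-dioxocyclohex-1-en-1-yl}-3-phenylpropanoate | C=C(C)CC[C@@H](CO)C[C@@]1(CC=C(C)C)C(=O)CC(O)=C([C@H](CC(=O)OC(C)(C)C)c2ccccc2)C1=O | intermediate
20 | tert-butyl(diphenyl)silyl ether of 19 at the primary alcohol | C=C(C)CC[C@@H](CO[Si](c2ccccc2)(c2ccccc2)C(C)(C)C)C[C@@]1(CC=C(C)C)C(=O)CC(O)=C([C@H](CC(=O)OC(C)(C)C)c2ccccc2)C1=O | intermediate
21 | (4S)-4-benzyl-3-propanoyl-1,3-oxazolidin-2-one | CCC(=O)N1[C@@H](Cc2ccccc2)COC1=O | starting material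
22 | (4S)-4-benzyl-3-[(2S,3R)-3-hydroxy-2-methylbutanoyl]-1,3-oxazolidin-2-one | O=C([C@@H](C)[C@@H](C)O)N1[C@@H](Cc2ccccc2)COC1=O | intermediate
23 | (4S)-4-benzyl-3-{(2S,3R)-2-methyl-3-[(triethylsilyl)oxy]butanoyl}-1,3-oxazolidin-2-one | O=C([C@@H](C)[C@@H](C)O[Si](CC)(CC)CC)N1[C@@H](Cc2ccccc2)COC1=O | intermediate
24 | (2S,3R)-2-methyl-3-[(triethylsilyl)oxy]butaneperoxoic acid | OOC(=O)[C@@H](C)[C@@H](C)O[Si](CC)(CC)CC | intermediate
25 | (2S,3R)-2-methyl-3-[(triethylsilyl)oxy]butanoic acid | OC(=O)[C@@H](C)[C@@H](C)O[Si](CC)(CC)CC | intermediate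
26 | enol ester of 20 with acid 25 (drawn as the C8a ester) | C=C(C)CC[C@@H](CO[Si](c2ccccc2)(c2ccccc2)C(C)(C)C)C[C@@]1(CC=C(C)C)C(=O)C=C(OC(=O)[C@@H](C)[C@@H](C)O[Si](CC)(CC)CC)C([C@H](CC(=O)OC(C)(C)C)c2ccccc2)=C1O | intermediate
27 | trione 20 acylated at C4a by the (2S,3R)-2-methyl-3-(triethylsilyloxy)butanoyl group (5,7-dienol form) | C=C(C)CC[C@@H](CO[Si](c2ccccc2)(c2ccccc2)C(C)(C)C)C[C@@]1(CC=C(C)C)C(O)=C(C(=O)[C@@H](C)[C@@H](C)O[Si](CC)(CC)CC)C(=O)C([C@H](CC(=O)OC(C)(C)C)c2ccccc2)=C1O | intermediate
28 | desilylated 27 with free (2S,3R)-3-hydroxy-2-methylbutanoyl group on C4a | C=C(C)CC[C@@H](CO[Si](c2ccccc2)(c2ccccc2)C(C)(C)C)C[C@@]1(CC=C(C)C)C(O)=C(C(=O)[C@@H](C)[C@@H](C)O)C(=O)C([C@H](CC(=O)OC(C)(C)C)c2ccccc2)=C1O | intermediate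
29 | tert-butyl ester of 34 with the isobutenyl group replaced by a tert-butyl(diphenyl)silyloxymethyl group, (2R,3S,6R,2'R) | C=C(C)CC[C@@H](CO[Si](c3ccccc3)(c3ccccc3)C(C)(C)C)C[C@@]1(CC=C(C)C)C(=O)C2=C(O)[C@@H](C)[C@@H](C)OC2=C([C@H](CC(=O)OC(C)(C)C)c2ccccc2)C1=O | intermediate
30 | primary alcohol from 29, (2R,3S,6R,2'R) | C=C(C)CC[C@@H](CO)C[C@@]1(CC=C(C)C)C(=O)C2=C(O)[C@@H](C)[C@@H](C)OC2=C([C@H](CC(=O)OC(C)(C)C)c2ccccc2)C1=O | intermediate
31 | aldehyde from 30, (2R,3S,6R,2'R) | C=C(C)CC[C@@H](C=O)C[C@@]1(CC=C(C)C)C(=O)C2=C(O)[C@@H](C)[C@@H](C)OC2=C([C@H](CC(=O)OC(C)(C)C)c2ccccc2)C1=O | intermediate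
32 | tert-butyl ester of 34 | C=C(C)CC[C@@H](C=C(C)C)C[C@@]1(CC=C(C)C)C(=O)C2=C(O)[C@@H](C)[C@@H](C)OC2=C([C@H](CC(=O)OC(C)(C)C)c2ccccc2)C1=O | intermediate
33 | trimethylsilyl ester of 34 silylated also at the C4 enol oxygen | C=C(C)CC[C@@H](C=C(C)C)C[C@@]1(CC=C(C)C)C(=O)C2=C(O[Si](C)(C)C)[C@@H](C)[C@@H](C)OC2=C([C@H](CC(=O)O[Si](C)(C)C)c2ccccc2)C1=O | intermediate
34 | (3R)-3-{(2R,3S,6S)-4-hydroxy-2,3-dimethyl-6-(3-methylbut-2-en-1-yl)-6-[(2R)-5-methyl-2-(2-methylprop-1-en-1-yl)hex-5-en-1-yl]-5,7-dioxo-3,5,6,7-tetrahydro-2H-chromen-8-yl}-3-phenylpropanoic acid | C=C(C)CC[C@@H](C=C(C)C)C[C@@]1(CC=C(C)C)C(=O)C2=C(O)[C@@H](C)[C@@H](C)OC2=C([C@H](CC(=O)O)c2ccccc2)C1=O | target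

## Step count and least certain steps

Total steps: 21. Longest linear sequence: 15 (steps 1 to 6, 10 to 12, 16 to 21). Steps 7 to 9 and 13 to 15 are side branches.

**Step 11 (key step).** The third equivalent of base may be spent on the ester without the C8 carbanion forming cleanly. The central carbon may be acylated by the ester arm in a competing six-membered closure. The liberated alkoxide may cleave the β-keto lactone by retro-Claisen reaction before the trione enolate has formed. The fallback replaces the dianion by a mono-enolate whose position is fixed by structure. It sets out from 18, which is O-methylated with trimethylsilyldiazomethane to the methyl enol ether F1 (either regioisomer has C8 as its only acidic ring-forming carbon, C4a being vinylic). One equivalent of LiN(SiMe3)2 then gives the C8 enolate, which acylates on the lactone to the cyclised methyl enol ether F2. Dilute aqueous acid hydrolyses the vinylogous ester, and the route is rejoined at 19.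

**Step 6.** O-acylation may compete with C-acylation at the fully substituted enolate, proton transfer from the product may stall conversion, and the facial preference for axial attack may be modest with so reactive an electrophile. The fallback forms the C–C bond by aldol addition instead. It sets out from 11, whose enolate is added to acetaldehyde at −78 °C to give the hydroxyethyl lactone F3 (carbinol epimers), and Dess–Martin oxidation returns to 12.

**Step 16.** The activated acid may lose configuration at its α-methyl centre through ketene formation, may eliminate the β-silyloxy group, or may stop at the enol ester. The fallback uses an acyl group with no stereocentre and no leaving group. It sets out from 20, which is C-acylated with tiglic acid under the same carbodiimide conditions to the tigloyl trione F4. Ring B is then closed by quinine-catalysed intramolecular oxa-Michael addition, the known kinetic route to cis-2,3-dimethylchromanones from ortho-tigloyl phenols, returning to the route at 29.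

**Step 17.** Closure may occur on the C5 oxygen instead of C8a. Acid may eliminate the β-hydroxy ketone to a tigloyl group that re-closes without stereocontrol. The cis ring may epimerise at C3, or the prenyl group may cyclise onto an enol oxygen. The fallback closes the ring at the carbinol carbon under neutral conditions and sets out from 20. Ethyl (S)-3-hydroxybutanoate is methylated by Fráter–Seebach alkylation to the anti hydroxy ester F5, silylated to the silyl ether ester F6 and saponified to the anti acid F7. C-acylation of 20 with F7 as in step 16 gives the anti acyl trione F8, and buffered fluoride gives the anti hydroxy ketone F9. Mitsunobu closure (PPh3, diisopropyl azodicarboxylate) with inversion at C2 returns to 29.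

**Step 20.** The hindered, basic ylide may enolise the α-branched aldehyde and epimerise C2', or may add too slowly. The fallback avoids the aldehyde altogether and sets out from 30. Mitsunobu reaction with 1-phenyl-1H-tetrazole-5-thiol gives the tetrazolyl sulfide F10, and molybdate-catalysed oxidation with H2O2 gives the tetrazolyl sulfone F11. Julia–Kocienski olefination of F11 with acetone (KN(SiMe3)2, −78 °C) returns to 32; here C2' is never α to a carbonyl.

## Further compounds

F1 | step 11 | methyl enol ether of 18 (drawn as the C8a ether) | C=C(C)CC[C@H]1COC(=O)[C@@](CC=C(C)C)(C1)C(=O)C=C(OC)C[C@H](CC(=O)OC(C)(C)C)c1ccccc1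
F2 | step 11 | C8a methyl enol ether of trione 19 | C=C(C)CC[C@@H](CO)C[C@@]1(CC=C(C)C)C(=O)C=C(OC)C([C@H](CC(=O)OC(C)(C)C)c2ccccc2)=C1O
F3 | step 6 | (3S,5R)-3-(1-hydroxyethyl)-5-(3-methylbut-3-en-1-yl)-3-(3-methylbut-2-en-1-yl)oxan-2-one, carbinol epimers | C=C(C)CC[C@H]1COC(=O)[C@@](CC=C(C)C)(C1)C(C)O
F4 | step 16 | trione 20 acylated at C4a by the (E)-2-methylbut-2-enoyl group | C=C(C)CC[C@@H](CO[Si](c2ccccc2)(c2ccccc2)C(C)(C)C)C[C@@]1(CC=C(C)C)C(O)=C(C(=O)/C(C)=C/C)C(=O)C([C@H](CC(=O)OC(C)(C)C)c2ccccc2)=C1O
F5 | step 17 | ethyl (2S,3S)-3-hydroxy-2-methylbutanoate | CCOC(=O)[C@@H](C)[C@H](C)O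
F6 | step 17 | ethyl (2S,3S)-2-methyl-3-[(triethylsilyl)oxy]butanoate | CCOC(=O)[C@@H](C)[C@H](C)O[Si](CC)(CC)CC
F7 | step 17 | (2S,3S)-2-methyl-3-[(triethylsilyl)oxy]butanoic acid | OC(=O)[C@@H](C)[C@H](C)O[Si](CC)(CC)CC
F8 | step 17 | trione 20 acylated at C4a by the (2S,3S)-2-methyl-3-(triethylsilyloxy)butanoyl group | C=C(C)CC[C@@H](CO[Si](c2ccccc2)(c2ccccc2)C(C)(C)C)C[C@@]1(CC=C(C)C)C(O)=C(C(=O)[C@@H](C)[C@H](C)O[Si](CC)(CC)CC)C(=O)C([C@H](CC(=O)OC(C)(C)C)c2ccccc2)=C1O
F9 | step 17 | desilylated F8 with free (2S,3S)-3-hydroxy-2-methylbutanoyl group on C4a | C=C(C)CC[C@@H](CO[Si](c2ccccc2)(c2ccccc2)C(C)(C)C)C[C@@]1(CC=C(C)C)C(O)=C(C(=O)[C@@H](C)[C@H](C)O)C(=O)C([C@H](CC(=O)OC(C)(C)C)c2ccccc2)=C1O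
F10 | step 20 | 1-phenyl-1H-tetrazol-5-yl sulfide from alcohol 30 | C=C(C)CC[C@@H](CSc3nnnn3-c3ccccc3)C[C@@]1(CC=C(C)C)C(=O)C2=C(O)[C@@H](C)[C@@H](C)OC2=C([C@H](CC(=O)OC(C)(C)C)c2ccccc2)C1=O
F11 | step 20 | 1-phenyl-1H-tetrazol-5-yl sulfone from F10 | C=C(C)CC[C@@H](CS(=O)(=O)c3nnnn3-c3ccccc3)C[C@@]1(CC=C(C)C)C(=O)C2=C(O)[C@@H](C)[C@@H](C)OC2=C([C@H](CC(=O)OC(C)(C)C)c2ccccc2)C1=O
A1 | alternative 1 | 2-[(2R)-2-(hydroxymethyl)-5-methylhex-5-en-1-yl]-2-(3-methylbut-2-en-1-yl)cyclohexane-1,3,5-trione | C=C(C)CC[C@@H](CO)CC1(CC=C(C)C)C(=O)CC(=O)CC1=O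
A2 | alternative 1 | (3R,4aS)-3-(3-methylbut-3-en-1-yl)-4a-(3-methylbut-2-en-1-yl)-2,3,4,4a-tetrahydro-5H-chromene-5,7(6H)-dione | C=C(C)CC[C@H]1COC2=CC(=O)CC(=O)[C@@]2(CC=C(C)C)C1
A3 | alternative 2 | ring A methyl ester carrying at C4a the Z tert-butyldimethylsilyl enol ether of a propanoyl group, a C8a methyl enol ether and a C7 tert-butyldimethylsilyl enol ether | C=C(C)CC[C@@H](C=C(C)C)C[C@@]1(CC=C(C)C)C(=O)C(/C(O[Si](C)(C)C(C)(C)C)=C/C)=C(OC)C([C@H](CC(=O)OC)c2ccccc2)=C1O[Si](C)(C)C(C)(C)C
A4 | alternative 2 | methyl ester of 34 as its C7 tert-butyldimethylsilyl enol ether, 4-keto form | C=C(C)CC[C@@H](C=C(C)C)C[C@@]1(CC=C(C)C)C(=O)C2=C(O[C@H](C)[C@H](C)C2=O)C([C@H](CC(=O)OC)c2ccccc2)=C1O[Si](C)(C)C(C)(C)C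
A5 | alternative 3 | C5-oxygen-tethered bicycle with a (2S,3S)-3-hydroxy-2-methylbutanoyl group on C4a and a free C8a enol, methyl ester | C=C(C)CC[C@H]1COC2=C(C(=O)[C@@H](C)[C@H](C)O)C(O)=C([C@H](CC(=O)OC)c3ccccc3)C(=O)[C@@]2(CC=C(C)C)C1
A6 | alternative 3 | tethered tricycle with ring B closed and the C2' arm bound as the C5 enol ether, methyl ester | C=C(C)CC[C@H]1COC2=C3C(=O)[C@@H](C)[C@@H](C)OC3=C([C@H](CC(=O)OC)c3ccccc3)C(=O)[C@@]2(CC=C(C)C)C1
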